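Rings: ring A is the formyl arene, ring B the central arene, ring C the pyranone and ring D the seven-membered dioxepinone lactone. Going round ring A, its carbons are the methyl carbon, the CH carbon, the hydroxyl carbon, the formyl carbon, the ether carbon and the carboxyl carbon.
Retrosynthesis: the formyl group is masked as a diethyl acetal. Ring A is cut at three bonds (hydroxyl carbon to formyl carbon, ether carbon to carboxyl carbon, CH carbon to hydroxyl carbon); the second cut also opens ring D and leaves an acyl group on one ring B oxygen and an alkynyl group on its neighbour. Ring C is cut at its aryl ketone and aryl ether bonds.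
Enabling feature: in ring A the hydroxyl carbon and the ether carbon are meta to each other with the formyl carbon between them. This is the pattern left by a ketene carbonyl carbon and the oxygen-bearing carbon of an ynol ether in a vinylketene benzannulation, and the ester oxygen and ether oxygen that carry these partners sit on adjacent carbons of ring B.
Forward order: ring B comes from an orcinol-derived triol; ring C is annulated by Friedel-Crafts acylation and oxa-Michael closure; the ether oxygen of ring B becomes an ynol ether and the ester oxygen a vinyl diazo ketoester; irradiation closes rings D and A together; acetal hydrolysis ends the route.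
Stereochemistry: the target has no stereocentre; the stereocentres of two transient intermediates are racemic and vanish in the step that forms them.

Key step: step 11

Remark: 2,4-dihydroxy-6-methylbenzaldehyde (the formylation product of orcinol) and 2,2-diethoxyacetaldehyde are taken as purchasable, and the acid-sensitive ynol ethers are assumed to be handled in base-washed glassware and used without storage.

## Route

Step 1
Reactants: 1 2,4-dihydroxy-6-methylbenzaldehyde
Product: 3 6-methylbenzene-1,2,4-triol, via aryl formate 2 (not isolated)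
Conditions: H2O2 (30% aq.), NaOH, H2O, 0 °C, argon; then aq. HCl
Reagents that add atoms: hydrogen peroxide, OO
Why: Dakin oxidation, in which the hydroperoxide adduct of the ortho- and para-hydroxylated aldehyde undergoes aryl migration to formate 2 and is saponified in the same pot, so the new oxygen sits unambiguously on the carbon that carried the formyl group.

Step 2
Reactants: 3 6-methylbenzene-1,2,4-triol, 4 3-methylbut-2-enoic acid
Product: 6 6,7-dihydroxy-2,2,5-trimethylchroman-4-one, via hydroxyaryl enone 5 (not isolated)
Conditions: P2O5 in MeSO3H, 70 °C, argon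
Reagents that add atoms: none
Why: Friedel-Crafts acylation by acid 4 under dehydrating acid should occur at the only ring position that is para to one hydroxyl and ortho to another, and oxa-Michael closure of enone 5 through the single neighbouring hydroxyl then gives the 2,2-dimethylchromanone with the methyl group peri to the ketone.

Step 3
Reactants: 6 6,7-dihydroxy-2,2,5-trimethylchroman-4-one
Product: 7 2,2,5-trimethyl-6,7-bis(triisopropylsilyloxy)chroman-4-one
Conditions: TIPSCl, imidazole, DMAP (cat.), DMF, 50 °C
Reagents that add atoms: triisopropylsilyl chloride, CC(C)[Si](Cl)(C(C)C)C(C)C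
Why: Silyl ether formation under imidazole catalysis should cap both phenols, and the chloride is preferred to the triflate so that the ketone is not turned into a silyl enol ether.

Step 4
Reactants: 7 2,2,5-trimethyl-6,7-bis(triisopropylsilyloxy)chroman-4-one
Product: 8 7-hydroxy-2,2,5-trimethyl-6-(triisopropylsilyloxy)chroman-4-one
Conditions: K2CO3 (1.1 equiv), MeOH/THF, 0 °C to rt; pH 7 buffer
Reagents that add atoms: none
Why: Base-mediated methanolysis of aryl silyl ethers is fastest for the most acidic phenol, here the oxygen at position 7 para to the ketone, while the silyl ether at position 6 flanked by the methyl group should survive and has no thermodynamic drive to migrate onto the better stabilised phenoxide at position 7.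

Step 5
Reactants: 9 2,2-diethoxyacetaldehyde, 10 carbon tetrabromide
Product: 11 1,1-dibromo-3,3-diethoxyprop-1-ene
Conditions: PPh3, Et3N, CH2Cl2, 0 °C
Reagents that add atoms: none
Why: Ramirez dibromo-olefination (the first stage of the Corey-Fuchs sequence) of an aldehyde, buffered with Et3N so that the acetal never meets HBr.

Step 6
Reactants: 8 7-hydroxy-2,2,5-trimethyl-6-(triisopropylsilyloxy)chroman-4-one, 11 1,1-dibromo-3,3-diethoxyprop-1-ene
Product: 13 7-(3,3-diethoxyprop-1-ynyloxy)-2,2,5-trimethyl-6-(triisopropylsilyloxy)chroman-4-one, via (Z)-bromo enol ether 12 (not isolated)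
Conditions: CuI (10 mol%), 2,2'-bipyridine (20 mol%), K3PO4, toluene, 110 °C; then KOtBu, 1,4-dioxane, rt
Reagents that add atoms: none
Why: Ullmann-type carbon-oxygen coupling under catalysis by monovalent copper replaces the bromine trans to the substituent of a 1,1-dibromoalkene, the resulting bromo enol ether 12 has hydrogen and bromine anti so that base-induced anti elimination with KOtBu should give the ynol ether, and the silyl group on the neighbouring oxygen blocks a second substitution to a cyclic ketene acetal.

Step 7
Reactants: 13 7-(3,3-diethoxyprop-1-ynyloxy)-2,2,5-trimethyl-6-(triisopropylsilyloxy)chroman-4-one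
Product: 14 7-(3,3-diethoxyprop-1-ynyloxy)-6-hydroxy-2,2,5-trimethylchroman-4-one
Conditions: TBAF (1.05 equiv), THF, -78 to 0 °C; pH 7 phosphate buffer
Reagents that add atoms: none
Why: Fluoride-mediated desilylation of an aryl silyl ether proceeds at low temperature, where ynol ether, acetal and ketone are inert, and the neutral buffered work-up keeps the freed phenol from adding to the ynol ether.

Step 8
Reactants: 14 7-(3,3-diethoxyprop-1-ynyloxy)-6-hydroxy-2,2,5-trimethylchroman-4-one, 15 bromoacetyl bromide
Product: 16 7-(3,3-diethoxyprop-1-ynyloxy)-2,2,5-trimethyl-4-oxochroman-6-yl bromoacetate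
Conditions: pyridine, CH2Cl2, -40 to 0 °C
Reagents that add atoms: none
Why: O-Acylation of a phenol by an acid bromide with pyridine as base, run cold and with excess pyridine so that the medium never turns acidic toward the ynol ether and the acetal.

Step 9
Reactants: 16 7-(3,3-diethoxyprop-1-ynyloxy)-2,2,5-trimethyl-4-oxochroman-6-yl bromoacetate
Product: 19 7-(3,3-diethoxyprop-1-ynyloxy)-2,2,5-trimethyl-4-oxochroman-6-yl diazoacetate, via N-alkyl ditosylhydrazide 17 (not isolated), via glyoxylate tosylhydrazone 18 (not isolated)
Conditions: N,N'-ditosylhydrazine (2 equiv), DBU (5 equiv), THF, 0 °C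
Reagents that add atoms: N,N'-ditosylhydrazine, Cc1ccc(cc1)S(=O)(=O)NNS(=O)(=O)c1ccc(C)cc1
Why: Diazoacetate synthesis by the ditosylhydrazine method, that is N-alkylation by the bromoacetate followed by two base-induced sulfinate eliminations (the second of Bamford-Stevens type), which brings in the diazo group without a sulfonyl azide that could add to the ynol ether.

Step 10
Reactants: 19 7-(3,3-diethoxyprop-1-ynyloxy)-2,2,5-trimethyl-4-oxochroman-6-yl diazoacetate, 20 methacrolein
Product: 22 7-(3,3-diethoxyprop-1-ynyloxy)-2,2,5-trimethyl-4-oxochroman-6-yl 2-diazo-4-methyl-3-oxopent-4-enoate, via diazo hydroxy ester 21 (not isolated)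
Conditions: DBU (20 mol%), DMSO, rt; then IBX (1.5 equiv), rt
Reagents that add atoms: none
Why: DBU-catalysed aldol-type addition of the acidic diazoacetate carbon-hydrogen bond to the aldehyde carbonyl, followed by IBX oxidation of the allylic alcohol 21 in the same DMSO solution, is a known one-pot entry to 2-diazo-3-keto esters, and the racemic carbinol centre of 21 is removed by the oxidation.

Step 11
Reactants: 22 7-(3,3-diethoxyprop-1-ynyloxy)-2,2,5-trimethyl-4-oxochroman-6-yl 2-diazo-4-methyl-3-oxopent-4-enoate
Product: 27 mollicellin B diethyl acetal, via acyl vinyl ketene 23 (not isolated), via cyclobutenone 24 (not isolated), via dienyl ketene 25 (not isolated), via cyclohexadienone 26 (not isolated)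
Conditions: hν (medium-pressure Hg lamp, Pyrex filter), degassed toluene, 0.005 M, 20 °C; then 80 °C
Reagents that add atoms: none
Why: Proposed new method: excitation of the diazo group in 22 should trigger a Wolff shift of the isopropenyl group (carbon migrates in preference to aryloxy) to give ketene 23, whose electrophilic carbonyl carbon is attacked by the acetal-bearing beta carbon of the ynol ether while its alpha carbon bonds to the oxygen-bearing alkyne carbon, so that a [2+2] cycloaddition gives cyclobutenone 24; warming opens 24 in a four-electron electrocyclic step to dienylketene 25, which closes by six-electron electrocyclisation onto the isopropenyl methylene carbon to dienone 26 and enolises to phenol 27. The closest known reaction type is the benzannulation of vinylketenes, made from cyclobutenones or by photochemical Wolff rearrangement of unsaturated diazo ketones, with alkoxyalkynes, siloxyalkynes and ynamides; not yet shown are the ester tether, the acyl group on the ketene and an aryl ynol ether partner. Ring D closes in the [2+2] event as a seven-membered ring through the bond between the ether carbon and the carboxyl carbon of ring A (the bond between the hydroxyl carbon and the acetal-bearing carbon forms in the same event), which is feasible because ketene and alkyne hang from oxygens on adjacent carbons of ring B, and ring A closes by the six-electron electrocyclisation through the bond between its CH carbon and its hydroxyl carbon. No stereocentre survives, since the quaternary carbon of racemic 24 becomes trigonal on ring opening. The regiochemistry required, beta carbon to ketene carbonyl, is the one that the polarity of both partners dictates and the only one the tether can reach, and the geometry required in 25, isopropenyl cis to the ketene, is enforced because the ester carbon and the aryloxy oxygen must remain cis on the ring D double bond. Direct photolysis at high dilution is chosen over a metal carbenoid so that cyclopropenation of the alkyne, ylide formation and intermolecular ketene trapping are kept out.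

Step 12
Reactants: 27 mollicellin B diethyl acetal
Product: 28 mollicellin B
Conditions: 0.5 M aq. HCl, THF, 20 °C
Reagents that add atoms: water, O
Why: Acid-catalysed acetal hydrolysis, assisted by the ortho hydroxyl, should need only dilute acid at room temperature, which leaves the depsidone lactone and the chromanone untouched.

## Compound list

1 | 2,4-dihydroxy-6-methylbenzaldehyde | Cc1cc(O)cc(O)c1C=O | starting material
2 | 2,4-dihydroxy-6-methylphenyl formate | Cc1cc(O)cc(O)c1OC=O | intermediate
3 | 6-methylbenzene-1,2,4-triol | Cc1cc(O)cc(O)c1O | intermediate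
4 | 3-methylbut-2-enoic acid | CC(C)=CC(=O)O | starting material
5 | 3-methyl-1-(3,4,6-trihydroxy-2-methylphenyl)but-2-en-1-one | Cc1c(O)c(O)cc(O)c1C(=O)C=C(C)C | intermediate
6 | 6,7-dihydroxy-2,2,5-trimethylchroman-4-one | Cc1c(O)c(O)cc2OC(C)(C)CC(=O)c12 | intermediate
7 | 2,2,5-trimethyl-6,7-bis(triisopropylsilyloxy)chroman-4-one | Cc1c(O[Si](C(C)C)(C(C)C)C(C)C)c(O[Si](C(C)C)(C(C)C)C(C)C)cc2OC(C)(C)CC(=O)c12 | intermediate
8 | 7-hydroxy-2,2,5-trimethyl-6-(triisopropylsilyloxy)chroman-4-one | Cc1c(O[Si](C(C)C)(C(C)C)C(C)C)c(O)cc2OC(C)(C)CC(=O)c12 | intermediate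
9 | 2,2-diethoxyacetaldehyde | CCOC(OCC)C=O | starting material
10 | carbon tetrabromide | BrC(Br)(Br)Br | starting material
11 | 1,1-dibromo-3,3-diethoxyprop-1-ene | CCOC(OCC)C=C(Br)Br | intermediate
12 | 7-[(Z)-1-bromo-3,3-diethoxyprop-1-enyloxy]-2,2,5-trimethyl-6-(triisopropylsilyloxy)chroman-4-one | Cc1c(O[Si](C(C)C)(C(C)C)C(C)C)c(O/C(Br)=C/C(OCC)OCC)cc2OC(C)(C)CC(=O)c12 | intermediate
13 | 7-(3,3-diethoxyprop-1-ynyloxy)-2,2,5-trimethyl-6-(triisopropylsilyloxy)chroman-4-one | Cc1c(O[Si](C(C)C)(C(C)C)C(C)C)c(OC#CC(OCC)OCC)cc2OC(C)(C)CC(=O)c12 | intermediate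
14 | 7-(3,3-diethoxyprop-1-ynyloxy)-6-hydroxy-2,2,5-trimethylchroman-4-one | Cc1c(O)c(OC#CC(OCC)OCC)cc2OC(C)(C)CC(=O)c12 | intermediate
15 | bromoacetyl bromide | BrCC(Br)=O | starting material
16 | 7-(3,3-diethoxyprop-1-ynyloxy)-2,2,5-trimethyl-4-oxochroman-6-yl bromoacetate | Cc1c(OC(=O)CBr)c(OC#CC(OCC)OCC)cc2OC(C)(C)CC(=O)c12 | intermediate
17 | 7-(3,3-diethoxyprop-1-ynyloxy)-2,2,5-trimethyl-4-oxochroman-6-yl 2-[1,2-bis(4-methylphenylsulfonyl)hydrazinyl]acetate | Cc1c(OC(=O)CN(NS(=O)(=O)c3ccc(C)cc3)S(=O)(=O)c3ccc(C)cc3)c(OC#CC(OCC)OCC)cc2OC(C)(C)CC(=O)c12 | intermediate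
18 | 7-(3,3-diethoxyprop-1-ynyloxy)-2,2,5-trimethyl-4-oxochroman-6-yl 2-[(4-methylphenylsulfonyl)hydrazinylidene]acetate | Cc1c(OC(=O)C=NNS(=O)(=O)c3ccc(C)cc3)c(OC#CC(OCC)OCC)cc2OC(C)(C)CC(=O)c12 | intermediate
19 | 7-(3,3-diethoxyprop-1-ynyloxy)-2,2,5-trimethyl-4-oxochroman-6-yl diazoacetate | Cc1c(OC(=O)C=[N+]=[N-])c(OC#CC(OCC)OCC)cc2OC(C)(C)CC(=O)c12 | intermediate
20 | methacrolein (2-methylprop-2-enal) | CC(=C)C=O | starting material
21 | 7-(3,3-diethoxyprop-1-ynyloxy)-2,2,5-trimethyl-4-oxochroman-6-yl 2-diazo-3-hydroxy-4-methylpent-4-enoate (racemic) | Cc1c(OC(=O)C(=[N+]=[N-])C(O)C(C)=C)c(OC#CC(OCC)OCC)cc2OC(C)(C)CC(=O)c12 | intermediate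
22 | 7-(3,3-diethoxyprop-1-ynyloxy)-2,2,5-trimethyl-4-oxochroman-6-yl 2-diazo-4-methyl-3-oxopent-4-enoate | Cc1c(OC(=O)C(=[N+]=[N-])C(=O)C(C)=C)c(OC#CC(OCC)OCC)cc2OC(C)(C)CC(=O)c12 | intermediate
23 | (aryloxycarbonyl)(isopropenyl)ketene: 7-(3,3-diethoxyprop-1-ynyloxy)-2,2,5-trimethyl-4-oxochroman-6-yl 3-methyl-2-(oxomethylidene)but-3-enoate | Cc1c(OC(=O)C(=C=O)C(C)=C)c(OC#CC(OCC)OCC)cc2OC(C)(C)CC(=O)c12 | intermediate
24 | cyclobutenone fused to ring D (4-isopropenyl, 2-diethoxymethyl, 3-aryloxy; racemic) | Cc1c2OC(=O)C3(C(C)=C)C(=O)C(C(OCC)OCC)=C3Oc2cc2OC(C)(C)CC(=O)c12 | intermediate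
25 | dienylketene with ring D closed (ring-opened form of 24) | Cc1c2OC(=O)C(C(C)=C)=C(C(=C=O)C(OCC)OCC)Oc2cc2OC(C)(C)CC(=O)c12 | intermediate
26 | cyclohexa-2,4-dienone tautomer of 27 | CC1=C2C(=O)Oc3c(C)c4C(=O)CC(C)(C)Oc4cc3OC2=C(C(OCC)OCC)C(=O)C1 | intermediate
27 | mollicellin B diethyl acetal | Cc1cc(O)c(C(OCC)OCC)c2c1C(=O)Oc1c(cc3c(c1C)C(=O)CC(C)(C)O3)O2 | intermediate
28 | mollicellin B | Cc1cc(O)c(C=O)c2c1C(=O)Oc1c(cc3c(c1C)C(=O)CC(C)(C)O3)O2 | target

## Step count and risks

Total step count: 12. Longest linear sequence: 11 steps (steps 1 to 4 and 6 to 12, from compound 1).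

Steps most likely to fail:

**Step 11 (proposed new method).** Three things may go wrong: the Wolff shift may lose to carbene side paths; the diazo group may add as a dipole across the ynol ether before irradiation; or the acylketene may be trapped through its ester carbonyl in a [4+2] mode instead of through its carbon-carbon double bond. The fallback builds ring A by the established two-component benzannulation and closes ring D afterwards by carbonylation; it sets out from 13 and returns at 27. 3-Methylbut-3-en-2-one (CC(=C)C(C)=O) is trifluoroacetylated with LiN(SiMe3)2 and 2,2,2-trifluoroethyl trifluoroacetate to 1,1,1-trifluoro-5-methylhex-5-ene-2,4-dione F1. Detrifluoroacetylative diazo transfer (MsN3, Et3N, aqueous MeCN) converts this into 1-diazo-3-methylbut-3-en-2-one F2. Irradiation of this diazo ketone with ynol ether 13 in CH2Cl2 and then warming to 80 °C should give, by the known intermolecular vinylketene benzannulation, 7-[2-(diethoxymethyl)-3-hydroxy-5-methylphenoxy]-2,2,5-trimethyl-6-(triisopropylsilyloxy)chroman-4-one F3, in which the ring A carbon that is to carry the lactone carbonyl still bears hydrogen. Iodination para to the new phenol with N-iodosuccinimide in MeCN at 0 °C should give 7-[2-(diethoxymethyl)-3-hydroxy-6-iodo-5-methylphenoxy]-2,2,5-trimethyl-6-(triisopropylsilyloxy)chroman-4-one F4. TBAF then frees the ring B phenol to give 7-[2-(diethoxymethyl)-3-hydroxy-6-iodo-5-methylphenoxy]-6-hydroxy-2,2,5-trimethylchroman-4-one F5. Aryloxycarbonylation (Pd(OAc)2, Xantphos, CO at 1 atm, Et3N, toluene, 80 °C, high dilution) closes the seven-membered lactone and delivers 27.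

**Step 6.** The hindered, electron-poor phenoxide may couple sluggishly, the silyl group may wander to the reacting oxygen at 110 °C, or the elimination may degrade the product. The fallback makes the ynol ether by enol triflate elimination of an aryloxymethyl ketone; it sets out from 8 and returns at 13. 1,1-Diethoxypropan-2-one is brominated on the methyl group (phenyltrimethylammonium tribromide, THF) to 3-bromo-1,1-diethoxypropan-2-one F6. Phenol 8 is O-alkylated with this bromo ketone (K2CO3, acetone) to 7-(3,3-diethoxy-2-oxopropoxy)-2,2,5-trimethyl-6-(triisopropylsilyloxy)chroman-4-one F7. The aryloxymethyl ketone is the most acidic site, so KN(SiMe3)2 and PhNTf2 at -78 °C should give the (Z)-enol triflate 7-[(Z)-3,3-diethoxy-2-(trifluoromethylsulfonyloxy)prop-1-enyloxy]-2,2,5-trimethyl-6-(triisopropylsilyloxy)chroman-4-one F8. Anti elimination with KOtBu in THF at -78 °C then gives 13.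

**Step 10.** The aldol addition may be outrun by dipolar cycloaddition of the diazoacetate to the enal, the adduct may revert, or the oxidant may attack the ynol ether. The fallback installs the whole keto ester by acylketene transfer and adds the diazo group last; it sets out from 14 and returns at 22, bypassing steps 8 to 10. Meldrum's acid is C-acylated with methacryloyl chloride (pyridine, CH2Cl2, 0 °C) to 5-(1-hydroxy-2-methylprop-2-enylidene)-2,2-dimethyl-1,3-dioxane-4,6-dione F9. Heating this acyl Meldrum's acid with phenol 14 in toluene at 80 °C releases the acylketene, which is trapped to give 7-(3,3-diethoxyprop-1-ynyloxy)-2,2,5-trimethyl-4-oxochroman-6-yl 4-methyl-3-oxopent-4-enoate F10. Regitz diazo transfer (4-acetamidobenzenesulfonyl azide, Et3N, MeCN, 0 °C) gives 22; it is stopped as soon as the keto ester is consumed, to limit addition of the azide to the ynol ether.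

## Further compounds

F1 | step 11 | 1,1,1-trifluoro-5-methylhex-5-ene-2,4-dione | CC(=C)C(=O)CC(=O)C(F)(F)F
F2 | step 11 | 1-diazo-3-methylbut-3-en-2-one | CC(=C)C(=O)C=[N+]=[N-]
F3 | step 11 | 7-[2-(diethoxymethyl)-3-hydroxy-5-methylphenoxy]-2,2,5-trimethyl-6-(triisopropylsilyloxy)chroman-4-one | Cc1cc(O)c(C(OCC)OCC)c(Oc2cc3OC(C)(C)CC(=O)c3c(C)c2O[Si](C(C)C)(C(C)C)C(C)C)c1
F4 | step 11 | 7-[2-(diethoxymethyl)-3-hydroxy-6-iodo-5-methylphenoxy]-2,2,5-trimethyl-6-(triisopropylsilyloxy)chroman-4-one | Cc1cc(O)c(C(OCC)OCC)c(Oc2cc3OC(C)(C)CC(=O)c3c(C)c2O[Si](C(C)C)(C(C)C)C(C)C)c1I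
F5 | step 11 | 7-[2-(diethoxymethyl)-3-hydroxy-6-iodo-5-methylphenoxy]-6-hydroxy-2,2,5-trimethylchroman-4-one | Cc1cc(O)c(C(OCC)OCC)c(Oc2cc3OC(C)(C)CC(=O)c3c(C)c2O)c1I
F6 | step 6 | 3-bromo-1,1-diethoxypropan-2-one | CCOC(OCC)C(=O)CBr
F7 | step 6 | 7-(3,3-diethoxy-2-oxopropoxy)-2,2,5-trimethyl-6-(triisopropylsilyloxy)chroman-4-one | Cc1c(O[Si](C(C)C)(C(C)C)C(C)C)c(OCC(=O)C(OCC)OCC)cc2OC(C)(C)CC(=O)c12
F8 | step 6 | 7-[(Z)-3,3-diethoxy-2-(trifluoromethylsulfonyloxy)prop-1-enyloxy]-2,2,5-trimethyl-6-(triisopropylsilyloxy)chroman-4-one | Cc1c(O[Si](C(C)C)(C(C)C)C(C)C)c(O/C=C(\OS(=O)(=O)C(F)(F)F)C(OCC)OCC)cc2OC(C)(C)CC(=O)c12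
F9 | step 10 | 5-(1-hydroxy-2-methylprop-2-enylidene)-2,2-dimethyl-1,3-dioxane-4,6-dione | CC(=C)C(O)=C1C(=O)OC(C)(C)OC1=O
F10 | step 10 | 7-(3,3-diethoxyprop-1-ynyloxy)-2,2,5-trimethyl-4-oxochroman-6-yl 4-methyl-3-oxopent-4-enoate | Cc1c(OC(=O)CC(=O)C(C)=C)c(OC#CC(OCC)OCC)cc2OC(C)(C)CC(=O)c12
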